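**Retrosynthetic overview**
1. The target is the threo-(7S,8S) 8-O-4′ ether. C9–OH comes from a vinyl group (ozonolysis/reduction), and the free phenol and acid come from an aryl acetate and a methyl ester cleaved at the end.
2. The C7–C8 bond is made from vanillin acetate and a (Z)-γ-aryloxyallyl-B(Ipc)2 reagent in which the oxygen-bearing C8 is the nucleophile; the chair transition state sets both stereocentres at once.
3. The allylborane comes from kinetic hydroboration of an aryloxyallene with (+)-Ipc2BH, so no strong base meets the ester-bearing arene.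
4. The aryloxyallene comes from the propargyl ether of methyl syringate (O-alkylation, then base-catalysed isomerisation).
5. No ring is formed; both arenes are bought.

Assumption: crystalline (+)-Ipc2BH (5, the enantiomer from (−)-α-pinene) is treated as a purchasable reagent; if made beforehand from (−)-α-pinene and BH3·SMe2, that preparation is not counted as a step.

**Step 1**
Reactants: 1 methyl syringate (methyl 4-hydroxy-3,5-dimethoxybenzoate); 2 propargyl bromide (3-bromoprop-1-yne)
Product: 3 methyl 3,5-dimethoxy-4-(prop-2-yn-1-yloxy)benzoate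
Conditions: K2CO3 (1.5 equiv), DMF, rt, 12 h
Reagents that add atoms: none
Why: Williamson ether synthesis (SN2); the phenoxide of 1, although flanked by two methoxy groups, alkylates cleanly with the unhindered propargylic bromide, and no stereocentre is involved.

**Step 2**
Reactants: 3 methyl 3,5-dimethoxy-4-(prop-2-yn-1-yloxy)benzoate
Product: 4 methyl 3,5-dimethoxy-4-(propa-1,2-dien-1-yloxy)benzoate
Conditions: KOtBu (0.2 equiv), THF, 0 °C → rt, 1 h; pH 7 buffer quench; filtration through basic alumina; used promptly
Reagents that add atoms: none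
Why: base-catalysed propargyl → allenyl prototropic isomerisation, the standard entry to aryloxyallenes; catalytic alkoxide at or below rt stops at the O-conjugated allene and limits ester transesterification and further isomerisation to the 1-propynyl ether; no stereocentre is involved.

**Step 3**
Reactants: 4 methyl 3,5-dimethoxy-4-(propa-1,2-dien-1-yloxy)benzoate (1.2 equiv); 5 (+)-diisopinocampheylborane (1.15 equiv); 6 vanillin acetate (4-formyl-2-methoxyphenyl acetate, 1.0 equiv)
Product: 9 methyl 4-{[(1S,2S)-1-(4-acetoxy-3-methoxyphenyl)-1-hydroxybut-3-en-2-yl]oxy}-3,5-dimethoxybenzoate, via (Z)-γ-aryloxyallylborane 7 (not isolated), via borinate adduct 8 (not isolated)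
Conditions: 4 + 5, THF, −25 °C, 5 h; then 6, −78 °C, 3 h; then pH 7 phosphate buffer/MeOH/30% H2O2, 0 °C → rt
Reagents that add atoms: none
Why: Proposed new method: kinetic hydroboration of the monosubstituted allene by the bulky dialkylborane should put boron on the unsubstituted terminus and deliver H to the central carbon from the face anti to OAr, giving the (Z)-γ-aryloxyallyl-B(Ipc)2 reagent 7 with a nucleophilic oxygen-bearing carbon; this then adds at −78 °C to the Re face of 6 through a Zimmerman–Traxler chair (OAr axial, face selected by the (−)-α-pinene-derived Ipc groups) to set the (1S,2S)-syn pair in one operation; the closest known chemistry is kinetic hydroboration of monosubstituted allenes with Ipc2BH-type boranes to (Z)-γ-substituted allylboranes, and Brown's (Z)-γ-alkoxyallyl-B(Ipc)2 allylborations (from lithiated allyl ethers), which give syn 1,2-diol monoethers in high ee.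

**Step 4**
Reactants: 9 methyl 4-{[(1S,2S)-1-(4-acetoxy-3-methoxyphenyl)-1-hydroxybut-3-en-2-yl]oxy}-3,5-dimethoxybenzoate
Product: 13 4-{[(1S,2S)-1,3-dihydroxy-1-(4-hydroxy-3-methoxyphenyl)propan-2-yl]oxy}-3,5-dimethoxybenzoic acid, via secondary ozonide 10 (not isolated), via α-aryloxy aldehyde 11 (not isolated), via diol diester 12 (not isolated)
Conditions: O3, CH2Cl2, −78 °C (Sudan Red 7B end point), N2 purge; NaBH4 (5 equiv), MeOH, −78 → 0 °C; then 2 M aq. LiOH (10 equiv), THF, rt → 40 °C; 1 M HCl to pH 3–4 at 0 °C
Reagents that add atoms: ozone, O=[O+][O-]; lithium hydroxide, [Li+].[OH-]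
Why: Criegee ozonolysis of the only alkene (far faster than attack on the arenes), borohydride reduction of the ozonide and aldehyde at low temperature before the α-aryloxy-β-hydroxy aldehyde can epimerise or undergo retro-aldol cleavage, then saponification of the aryl acetate and the methyl benzoate in the same flask; C7 and C8 are not touched, so (7S,8S) is retained.

**Compound list**
1 | methyl syringate (methyl 4-hydroxy-3,5-dimethoxybenzoate) | COC(=O)c1cc(OC)c(O)c(OC)c1 | starting material
2 | propargyl bromide (3-bromoprop-1-yne) | C#CCBr | starting material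
3 | methyl 3,5-dimethoxy-4-(prop-2-yn-1-yloxy)benzoate | COC(=O)c1cc(OC)c(OCC#C)c(OC)c1 | intermediate
4 | methyl 3,5-dimethoxy-4-(propa-1,2-dien-1-yloxy)benzoate | COC(=O)c1cc(OC)c(OC=C=C)c(OC)c1 | intermediate
5 | (+)-diisopinocampheylborane, (+)-Ipc2BH, the enantiomer from (−)-α-pinene (oxidation gives (1S,2S,3S,5R)-isopinocampheol) | B([C@H]1C[C@H]2C[C@@H]([C@@H]1C)C2(C)C)[C@H]1C[C@H]2C[C@@H]([C@@H]1C)C2(C)C | starting material
6 | vanillin acetate (4-formyl-2-methoxyphenyl acetate) | CC(=O)Oc1ccc(C=O)cc1OC | starting material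
7 | methyl 4-{[(Z)-3-(diisopinocampheylboryl)prop-1-en-1-yl]oxy}-3,5-dimethoxybenzoate (not isolated) | COC(=O)c1cc(OC)c(O/C=C\CB([C@H]2C[C@H]3C[C@@H]([C@@H]2C)C3(C)C)[C@H]2C[C@H]3C[C@@H]([C@@H]2C)C3(C)C)c(OC)c1 | intermediate
8 | O-B(Ipc)2 borinate of 9, chain centres (1S,2S) as in 9 (not isolated) | COc1cc([C@H](OB([C@H]3C[C@H]4C[C@@H]([C@@H]3C)C4(C)C)[C@H]3C[C@H]4C[C@@H]([C@@H]3C)C4(C)C)[C@H](C=C)Oc2c(OC)cc(C(=O)OC)cc2OC)ccc1OC(C)=O | intermediate
9 | methyl 4-{[(1S,2S)-1-(4-acetoxy-3-methoxyphenyl)-1-hydroxybut-3-en-2-yl]oxy}-3,5-dimethoxybenzoate (syn) | COc1cc([C@H](O)[C@H](C=C)Oc2c(OC)cc(C(=O)OC)cc2OC)ccc1OC(C)=O | intermediate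
10 | secondary ozonide of 9: vinyl replaced by 1,2,4-trioxolan-3-yl (epimers at the trioxolane carbon), both chain centres arranged as in 9 (not isolated) | COc1cc([C@H](O)[C@H](C3OCOO3)Oc2c(OC)cc(C(=O)OC)cc2OC)ccc1OC(C)=O | intermediate
11 | methyl 4-{[(2R,3S)-3-(4-acetoxy-3-methoxyphenyl)-3-hydroxy-1-oxopropan-2-yl]oxy}-3,5-dimethoxybenzoate; same spatial arrangement as 9, the C-2 descriptor changes only through CIP priority (not isolated) | COc1cc([C@H](O)[C@H](C=O)Oc2c(OC)cc(C(=O)OC)cc2OC)ccc1OC(C)=O | intermediate
12 | methyl 4-{[(1S,2S)-1-(4-acetoxy-3-methoxyphenyl)-1,3-dihydroxypropan-2-yl]oxy}-3,5-dimethoxybenzoate (not isolated) | COc1cc([C@H](O)[C@H](CO)Oc2c(OC)cc(C(=O)OC)cc2OC)ccc1OC(C)=O | intermediate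
13 | 4-{[(1S,2S)-1,3-dihydroxy-1-(4-hydroxy-3-methoxyphenyl)propan-2-yl]oxy}-3,5-dimethoxybenzoic acid (threo, 7S,8S) | COc1cc([C@H](O)[C@H](CO)Oc2c(OC)cc(C(=O)O)cc2OC)ccc1O | target

**Totals**
Total step count: 4. Longest linear sequence: 4 (1 → 3 → 4 → 9 → 13).

**Steps most likely to fail, with fallbacks**

Step 3 (highest risk). The hydroboration could go to the central allene carbon, the (Z)-allylborane could equilibrate to (E), or the enantioselectivity could be modest. The fallback sets out from 4 and comes back at 9. Allene 4 is hydroborated with pinacolborane under Pt(0) catalysis (Pt(dba)2/P(t-Bu)3, toluene, 50 °C) to the isolable, configurationally stable methyl 3,5-dimethoxy-4-{[(Z)-3-(4,4,5,5-tetramethyl-1,3,2-dioxaborolan-2-yl)prop-1-en-1-yl]oxy}benzoate F3. This boronate is then added to 6 under chiral phosphoric acid catalysis ((R)-TRIP, 5 mol %, toluene, −30 °C; the acid enantiomer is the one that directs Re-face attack, to be confirmed on the first run). The chair transition state again gives the syn adduct, the O-pinacolboryl ether of 9 F4, which is hydrolysed on work-up to 9. Enantiocontrol thus moves from a stoichiometric kinetic dialkylborane to a catalyst acting on a stable boronate.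

Step 2. The methyl ester could be transesterified or cleaved by the alkoxide, or the allene could isomerise further to the 1-propynyl ether. The fallback sets out from 3 and comes back at 4. Ester 3 is saponified (LiOH, THF/H2O) to 3,5-dimethoxy-4-(prop-2-yn-1-yloxy)benzoic acid F1. The acid is isomerised with KOtBu (1.3 equiv, THF/t-BuOH, rt) as its carboxylate, which alkoxide cannot attack, to potassium 3,5-dimethoxy-4-(propa-1,2-dien-1-yloxy)benzoate F2. The salt is methylated directly with MeI in DMF, so the acid-sensitive allenyl ether never sees acid, and this returns 4.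

Step 4. Ozone could attack the electron-rich arenes, or the three-stage one-flask sequence could give a mixture that is hard to purify. The fallback sets out from 9 and comes back at 12. Alkene 9 is dihydroxylated (OsO4 cat., NMO, acetone/H2O) to methyl 4-{[1-(4-acetoxy-3-methoxyphenyl)-1,3,4-trihydroxybutan-2-yl]oxy}-3,5-dimethoxybenzoate F5 (C-1 and C-2 arranged as in 9, C-3 epimers). The diol is cleaved with NaIO4 (pH 7, 0 °C; the phenol is still acetylated, so periodate cannot oxidise it) to aldehyde 11, which is reduced at once with NaBH4 to 12. Compound 12 is isolated this time, and the LiOH saponification to 13 is run as a separate, clean operation.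

**Further compounds**
F1 | step 2 | 3,5-dimethoxy-4-(prop-2-yn-1-yloxy)benzoic acid | OC(=O)c1cc(OC)c(OCC#C)c(OC)c1
F2 | step 2 | potassium 3,5-dimethoxy-4-(propa-1,2-dien-1-yloxy)benzoate | [K+].[O-]C(=O)c1cc(OC)c(OC=C=C)c(OC)c1
F3 | step 3 | methyl 3,5-dimethoxy-4-{[(Z)-3-(4,4,5,5-tetramethyl-1,3,2-dioxaborolan-2-yl)prop-1-en-1-yl]oxy}benzoate | COC(=O)c1cc(OC)c(O/C=C\CB2OC(C)(C)C(C)(C)O2)c(OC)c1
F4 | step 3 | O-pinacolboryl ether of 9, chain centres as in 9 | COc1cc([C@H](OB3OC(C)(C)C(C)(C)O3)[C@H](C=C)Oc2c(OC)cc(C(=O)OC)cc2OC)ccc1OC(C)=O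
F5 | step 4 | methyl 4-{[1-(4-acetoxy-3-methoxyphenyl)-1,3,4-trihydroxybutan-2-yl]oxy}-3,5-dimethoxybenzoate, C-1 and C-2 as in 9, C-3 epimers | COc1cc([C@H](O)[C@H](C(O)CO)Oc2c(OC)cc(C(=O)OC)cc2OC)ccc1OC(C)=O
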